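**Assumption:** the target has no stereocentre (it is achiral), so no enantiocontrol is needed; compound numbers follow the forward route, and LDA is used as a commercial solution.

## Retrosynthetic overview

1. 12 ⇒ benzyl ether 11 (final O-debenzylation); 11 ⇒ alcohol 8 + docosanoic acid 9 (ester C–O bond).
2. 8 ⇒ saturated ester 7 ⇒ cinnamate 6 ⇒ β-hydroxy ester 4 (ester reduction, conjugate reduction, dehydration).
3. Key C–C disconnection: the Cα–Cβ bond of 4 ⇒ 4-(benzyloxy)benzaldehyde 1 + methyl acetate 2 (intermolecular ester aldol addition).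
4. No ring is formed: the benzene ring is bought in with 1.

## Route

**Step 1**
Reactants: 1 4-(benzyloxy)benzaldehyde; 2 methyl acetate
Product: 4 rac-methyl 3-[4-(benzyloxy)phenyl]-3-hydroxypropanoate, via methyl acetate lithium enolate 3 (not isolated)
Conditions: LDA (1.2 equiv), THF, −78 °C; 2 (1.2 equiv), 30 min; then 1, −78 °C, 1 h; AcOH quench at −78 °C
Reagents that add atoms: none
Why: Directed aldol addition of a preformed lithium ester enolate to a non-enolisable aromatic aldehyde is irreversible at −78 °C; the new carbinol centre forms as a racemate and is removed in step 2.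

**Step 2**
Reactants: 4 rac-methyl 3-[4-(benzyloxy)phenyl]-3-hydroxypropanoate
Product: 6 methyl (E)-3-[4-(benzyloxy)phenyl]prop-2-enoate, via benzylic mesylate 5 (not isolated)
Conditions: MsCl (1.3 equiv), Et3N (2 equiv), CH2Cl2, 0 °C; then DBU (2.5 equiv), 0 °C → rt
Reagents that add atoms: none
Why: Mesylation followed by base-mediated E1cB β-elimination of the activated benzylic leaving group gives the conjugated, thermodynamically favoured E-cinnamate.

**Step 3**
Reactants: 6 methyl (E)-3-[4-(benzyloxy)phenyl]prop-2-enoate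
Product: 7 methyl 3-[4-(benzyloxy)phenyl]propanoate
Conditions: NaBH4 (3 equiv, portionwise), NiCl2·6H2O (0.2 equiv), MeOH/THF, 0 °C
Reagents that add atoms: none
Why: Nickel boride conjugate reduction saturates the electron-poor C=C at 0 °C and leaves the methyl ester and the aryl benzyl ether intact, which Pd/H2 would not.

**Step 4**
Reactants: 7 methyl 3-[4-(benzyloxy)phenyl]propanoate
Product: 8 3-[4-(benzyloxy)phenyl]propan-1-ol
Conditions: LiAlH4 (1.2 equiv), THF, 0 °C → rt; Fieser work-up
Reagents that add atoms: none
Why: LiAlH4 hydride reduction of an ester to the primary alcohol is clean, and benzyl ethers are inert to it.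

**Step 5**
Reactants: 8 3-[4-(benzyloxy)phenyl]propan-1-ol; 9 docosanoic acid
Product: 11 3-[4-(benzyloxy)phenyl]propyl docosanoate, via O-docosanoylisourea 10 (not isolated)
Conditions: 9 (1.1 equiv), DCC (1.2 equiv), DMAP (0.1 equiv), CH2Cl2/THF, 0 °C → rt, 12 h; filter
Reagents that add atoms: none
Why: Steglich esterification acylates the unhindered primary alcohol through the DCC-activated acid with DMAP as acyl-transfer catalyst, and the phenol is masked so only one hydroxyl can react.

**Step 6**
Reactants: 11 3-[4-(benzyloxy)phenyl]propyl docosanoate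
Product: 12 3-(4-hydroxyphenyl)propyl docosanoate
Conditions: H2 (1 atm), 10% Pd/C, EtOAc/THF, rt
Reagents that add atoms: none
Why: Pd-catalysed hydrogenolysis cleaves the benzyl aryl ether under neutral conditions that leave the alkyl ester and the arene untouched.

## Compound list

1 | 4-(benzyloxy)benzaldehyde | O=Cc1ccc(OCc2ccccc2)cc1 | starting material
2 | methyl acetate | COC(C)=O | starting material
3 | methyl acetate lithium enolate (not isolated) | [Li+].[O-]C(=C)OC | intermediate
4 | rac-methyl 3-[4-(benzyloxy)phenyl]-3-hydroxypropanoate | COC(=O)CC(O)c1ccc(OCc2ccccc2)cc1 | intermediate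
5 | rac-methyl 3-[4-(benzyloxy)phenyl]-3-(methylsulfonyloxy)propanoate (not isolated) | COC(=O)CC(OS(C)(=O)=O)c1ccc(OCc2ccccc2)cc1 | intermediate
6 | methyl (E)-3-[4-(benzyloxy)phenyl]prop-2-enoate | COC(=O)/C=C/c1ccc(OCc2ccccc2)cc1 | intermediate
7 | methyl 3-[4-(benzyloxy)phenyl]propanoate | COC(=O)CCc1ccc(OCc2ccccc2)cc1 | intermediate
8 | 3-[4-(benzyloxy)phenyl]propan-1-ol | OCCCc1ccc(OCc2ccccc2)cc1 | intermediate
9 | docosanoic acid (behenic acid) | CCCCCCCCCCCCCCCCCCCCCC(=O)O | starting material
10 | N,N'-dicyclohexyl-O-docosanoylisourea (not isolated) | CCCCCCCCCCCCCCCCCCCCCC(=O)OC(=NC1CCCCC1)NC1CCCCC1 | intermediate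
11 | 3-[4-(benzyloxy)phenyl]propyl docosanoate | CCCCCCCCCCCCCCCCCCCCCC(=O)OCCCc1ccc(OCc2ccccc2)cc1 | intermediate
12 | 3-(4-hydroxyphenyl)propyl docosanoate | CCCCCCCCCCCCCCCCCCCCCC(=O)OCCCc1ccc(O)cc1 | target

## Summary

Total step count: 6. Longest linear sequence: 6 steps (1 → 12).

**Steps most likely to fail, with fallbacks**

Step 3 (partial O-debenzylation or incomplete conjugate reduction). The fallback sets out from 6 and comes back at 7. Hydrogenate 6 fully (H2, 10% Pd/C, MeOH/EtOAc, rt), which saturates the alkene and removes the benzyl group, to give methyl 3-(4-hydroxyphenyl)propanoate F1. Then re-benzylate the phenol (BnBr, K2CO3, acetone, reflux) to reach 7.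

Step 1 (retro-aldol, ester self-condensation or incomplete conversion). The fallback sets out from 1 and comes back at 6, bypassing steps 1 and 2. A Knoevenagel–Doebner condensation of 1 with malonic acid (pyridine, cat. piperidine, 100 °C) passes through 2-[4-(benzyloxy)benzylidene]malonic acid F2 (not isolated). This decarboxylates in the flask to (E)-3-[4-(benzyloxy)phenyl]prop-2-enoic acid F3. O-Methylation of the acid (MeI, K2CO3, DMF, rt) gives 6.

Step 5 (N-acylurea formation, poor solubility of the waxy acid, DCU removal). The fallback sets out from 8 and comes back at 11, reversing the polarity of the ester bond formation. Appel bromination of 8 (CBr4, PPh3, CH2Cl2, 0 °C) gives 1-(benzyloxy)-4-(3-bromopropyl)benzene F4. Acid 9 is deprotonated with Cs2CO3 in DMF to caesium docosanoate F5 (not isolated), which displaces the bromide of F4 by SN2 at 60 °C to give 11.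

## Further compounds

F1 | step 3 | methyl 3-(4-hydroxyphenyl)propanoate | COC(=O)CCc1ccc(O)cc1
F2 | step 1 | 2-[4-(benzyloxy)benzylidene]malonic acid | OC(=O)C(=Cc1ccc(OCc2ccccc2)cc1)C(O)=O
F3 | step 1 | (E)-3-[4-(benzyloxy)phenyl]prop-2-enoic acid | OC(=O)/C=C/c1ccc(OCc2ccccc2)cc1
F4 | step 5 | 1-(benzyloxy)-4-(3-bromopropyl)benzene | BrCCCc1ccc(OCc2ccccc2)cc1
F5 | step 5 | caesium docosanoate | [Cs+].CCCCCCCCCCCCCCCCCCCCCC(=O)[O-]
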